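**Retrosynthetic overview**
1. The target is epigallocatechin-(4β→8)-epigallocatechin 3-O-gallate-(4β→8)-epigallocatechin. No ring is built: rings A, B and C of all three units come intact from (−)-epigallocatechin (EGC), and the galloyl ring from gallic acid.
2. Key disconnection: middle C4–bottom C8, made at the ketone level. Ring A of perbenzylated EGC attacks the C4 enolonium of the middle-unit flavan-3-one, so two natively nucleophilic carbons are joined.
3. Middle C3: hydride reduction anti to the new C4 aryl, then Mitsunobu inversion with the gallic acid, which sets 3R and the ester together.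
4. Top C4–middle C8 bond: Lewis-acid coupling of a 4β-alkoxy EGC donor, then global hydrogenolysis.
5. Order: middle–bottom C–C bond, C3 gallate, top–middle C–C bond, debenzylation.

Assumption: (−)-epigallocatechin (1) and 3,4,5-tris(benzyloxy)benzoic acid (9) are bought; the target SMILES is read as top unit (2R,3R,4R), middle unit (2R,3R,4S) carrying the gallate, bottom unit (2R,3R), both links 4β→8 (3,4-trans).

**Route**

Step 1
Reactants: 1 (−)-epigallocatechin
Product: 2 penta-O-benzyl-EGC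
Conditions: BnBr, K2CO3, DMF, 0 °C → rt, Ar
Reagents that add atoms: benzyl bromide, BrCc1ccccc1
Why: Williamson etherification in which K2CO3 deprotonates only the five phenols, so the aliphatic 3-OH stays free and C2 and C3 are untouched when air is excluded.

Step 2
Reactants: 2 penta-O-benzyl-EGC
Product: 3 hexa-O-benzyl-EGC
Conditions: NaH, BnBr, Bu4NI (cat.), THF/DMF, 0 °C → rt
Reagents that add atoms: benzyl bromide, BrCc1ccccc1
Why: Williamson etherification with NaH caps the remaining secondary alcohol, which is safe for C2 because all phenols are already ethers, and leaves ring A of 3 as its only nucleophilic part for step 5.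

Step 3
Reactants: 2 penta-O-benzyl-EGC
Product: 4 penta-O-benzyl-flavan-3-one (2R)
Conditions: Dess–Martin periodinane, wet CH2Cl2, rt
Reagents that add atoms: none
Why: Dess–Martin oxidation of the secondary alcohol under neutral, non-enolizing conditions gives the flavan-3-one with the C2 centre intact, as is established for benzylated catechin-type alcohols.

Step 4
Reactants: 4 penta-O-benzyl-flavan-3-one
Product: 5 silyl enol ether (C3=C4)
Conditions: LiN(SiMe3)2, Me3SiCl, THF, −78 °C; pentane, filter; used crude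
Reagents that add atoms: chlorotrimethylsilane, C[Si](C)(C)Cl
Why: Kinetic enolate trapping with internal quench, in which the amide base takes a proton from the unhindered benzylic C4–H2 and not from the tertiary, oxygen-bearing C2–H, so the ring-A-conjugated C3=C4 silyl enol ether forms and C2 is not enolized.

Step 5
Reactants: 5 silyl enol ether; 3 hexa-O-benzyl-EGC
Product: 7 dimer ketone (middle C4–bottom C8 bond; 2R,4R in the ketone unit), via enolonium 6 (not isolated)
Conditions: PhI(OH)OTs (1.2 equiv), BF3·OEt2, CH2Cl2, −78 °C, 10 min; then 3 (2 equiv), −78 → −40 °C; aq NaHCO3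
Reagents that add atoms: [hydroxy(tosyloxy)iodo]benzene, OI(c1ccccc1)OS(=O)(=O)c1ccc(C)cc1 (its PhI(OTs) part is in 6 only and is lost before 7)
Why: Proposed new method: umpoled ketone α-arylation through a hypervalent-iodine enolonium, whose closest known reaction type is the PhI(OH)OTs/BF3 arylation of ketone silyl enol ethers by indoles and pyrroles; the enol ether attacks iodine to give the O-bound iodane 6 in which C4, natively a nucleophilic enol carbon, is electrophilic, the equally nucleophilic C8 of ring A of 3 (the position that reacts in Lewis-acid flavan couplings) attacks it in a Friedel–Crafts sense with loss of PhI, and the new C4 centre is set trans to the C2 aryl (4β) both kinetically (attack anti to that aryl) and thermodynamically (the acidic C4–H lets the ketone settle with the new aryl pseudoaxial, away from the peri 5-OBn).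

Step 6
Reactants: 7 dimer ketone
Product: 8 dimer 3S-alcohol (2,3-trans-3,4-cis in the middle unit)
Conditions: NaBH4, CeCl3·7H2O, MeOH/THF, −40 °C
Reagents that add atoms: none
Why: Luche-type borohydride reduction in which hydride reaches C3 only from the face opposite the pseudoaxial C4 aryl, which sets C3 as 3S (OH cis to the C4 aryl, trans to the C2 aryl, the epimer of what the target needs), while the cold CeCl3-buffered medium avoids enolization at C2 and C4.

Step 7
Reactants: 8 dimer 3S-alcohol; 9 3,4,5-tris(benzyloxy)benzoic acid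
Product: 10 dimer gallate (middle unit 2R,3R,4R; 2,3-cis-3,4-trans)
Conditions: PPh3, DIAD, toluene, 0 → 40 °C
Reagents that add atoms: none
Why: Mitsunobu esterification in which the oxyphosphonium of the equatorial 3S alcohol is displaced by the carboxylate of 9 in an SN2 step with inversion, which sets the required 3R centre and installs the gallate in one operation, the backside (ring-C axial) approach being open because O1 and C4a carry no syn-axial hydrogens and no anti-periplanar hydrogen is available for E2.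

Step 8
Reactants: 2 penta-O-benzyl-EGC
Product: 11 4β-(2-hydroxyethoxy)-penta-O-benzyl-EGC
Conditions: DDQ, HOCH2CH2OH, CH2Cl2, rt
Reagents that add atoms: ethane-1,2-diol, OCCO
Why: Oxidative C4 functionalization in which DDQ takes a hydride from the ring-A-activated benzylic C4–H and ethylene glycol adds trans to the 3-OH (4β), the established activation of benzylated 2,3-cis flavan-3-ols.

Step 9
Reactants: 11 4β-(2-hydroxyethoxy)-penta-O-benzyl-EGC; 10 dimer gallate
Product: 12 nonadeca-O-benzyl trimer (top 3-OH free)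
Conditions: TMSOTf (0.2 equiv), 4 Å MS, CH2Cl2, −78 °C; 11 added slowly to 10
Reagents that add atoms: none
Why: Lewis-acid Friedel–Crafts flavan coupling in which ionization of the C4 ether and attack by C8 of the middle unit of 10, the most nucleophilic free ring-A position, anti to the C3 oxygen gives the 4β (3,4-trans) interflavan bond, the well-precedented outcome in the 2,3-cis series, while slow addition of 11 limits its self-condensation.

Step 10
Reactants: 12 nonadeca-O-benzyl trimer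
Product: 13 target CNP0278699.1
Conditions: H2 (1 atm), Pd(OH)2/C, THF/MeOH/H2O, rt
Reagents that add atoms: none
Why: Hydrogenolysis over Pd(OH)2 cleaves all nineteen benzyl ethers and leaves the aryl ester, both interflavan bonds and every stereocentre untouched.

**Compound list**

1 | (−)-epigallocatechin, (2R,3R)-2-(3,4,5-trihydroxyphenyl)chroman-3,5,7-triol | O[C@@H]1Cc2c(O)cc(O)cc2O[C@@H]1c1cc(O)c(O)c(O)c1 | starting material

2 | (2R,3R)-5,7-bis(benzyloxy)-2-[3,4,5-tris(benzyloxy)phenyl]chroman-3-ol (penta-O-benzyl-EGC) | O[C@@H]1Cc2c(OCc9ccccc9)cc(OCc9ccccc9)cc2O[C@@H]1c1cc(OCc9ccccc9)c(OCc9ccccc9)c(OCc9ccccc9)c1 | intermediate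

3 | (2R,3R)-3,5,7-tris(benzyloxy)-2-[3,4,5-tris(benzyloxy)phenyl]chroman (hexa-O-benzyl-EGC) | C(c9ccccc9)O[C@@H]1Cc2c(OCc9ccccc9)cc(OCc9ccccc9)cc2O[C@@H]1c1cc(OCc9ccccc9)c(OCc9ccccc9)c(OCc9ccccc9)c1 | intermediate

4 | (2R)-5,7-bis(benzyloxy)-2-[3,4,5-tris(benzyloxy)phenyl]chroman-3-one | O=C1Cc2c(OCc9ccccc9)cc(OCc9ccccc9)cc2O[C@@H]1c1cc(OCc9ccccc9)c(OCc9ccccc9)c(OCc9ccccc9)c1 | intermediate

5 | (2R)-5,7-bis(benzyloxy)-2-[3,4,5-tris(benzyloxy)phenyl]-3-(trimethylsilyloxy)-2H-chromene (C3=C4 silyl enol ether of 4) | C[Si](C)(C)OC1=Cc2c(OCc9ccccc9)cc(OCc9ccccc9)cc2O[C@@H]1c1cc(OCc9ccccc9)c(OCc9ccccc9)c(OCc9ccccc9)c1 | intermediate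

6 | enolonium: O-bound phenyl(tosyloxy)iodanyl enol ether of 4 (C3–O–I(Ph)OTs, C3=C4, 2R), electrophilic at C4 | Cc1ccc(cc1)S(=O)(=O)OI(c1ccccc1)OC1=Cc2c(OCc9ccccc9)cc(OCc9ccccc9)cc2O[C@@H]1c1cc(OCc9ccccc9)c(OCc9ccccc9)c(OCc9ccccc9)c1 | intermediate

7 | dimer ketone: (2R,4R)-chroman-3-one 4 carrying at C4 (β, trans to the C2 aryl) the C8 of hexa-O-benzyl-EGC (2R,3R) | O=C1[C@@H](c2c(OCc9ccccc9)cc(OCc9ccccc9)c3c2O[C@H](c2cc(OCc9ccccc9)c(OCc9ccccc9)c(OCc9ccccc9)c2)[C@H](OCc9ccccc9)C3)c2c(OCc9ccccc9)cc(OCc9ccccc9)cc2O[C@@H]1c1cc(OCc9ccccc9)c(OCc9ccccc9)c(OCc9ccccc9)c1 | intermediate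

8 | dimer 3S-alcohol: upper unit (2R,3S,4R), 2,3-trans-3,4-cis (3-OH cis to the C4 aryl), lower unit hexa-O-benzyl-EGC linked at C8 | O[C@H]1[C@@H](c2c(OCc9ccccc9)cc(OCc9ccccc9)c3c2O[C@H](c2cc(OCc9ccccc9)c(OCc9ccccc9)c(OCc9ccccc9)c2)[C@H](OCc9ccccc9)C3)c2c(OCc9ccccc9)cc(OCc9ccccc9)cc2O[C@@H]1c1cc(OCc9ccccc9)c(OCc9ccccc9)c(OCc9ccccc9)c1 | intermediate

9 | 3,4,5-tris(benzyloxy)benzoic acid | OC(=O)c1cc(OCc9ccccc9)c(OCc9ccccc9)c(OCc9ccccc9)c1 | starting material

10 | dimer gallate: tetradeca-O-benzyl epigallocatechin 3-O-gallate-(4β→8)-epigallocatechin, upper unit (2R,3R,4R), 2,3-cis-3,4-trans | O=C(O[C@@H]1[C@@H](c2c(OCc9ccccc9)cc(OCc9ccccc9)c3c2O[C@H](c2cc(OCc9ccccc9)c(OCc9ccccc9)c(OCc9ccccc9)c2)[C@H](OCc9ccccc9)C3)c2c(OCc9ccccc9)cc(OCc9ccccc9)cc2O[C@@H]1c1cc(OCc9ccccc9)c(OCc9ccccc9)c(OCc9ccccc9)c1)c1cc(OCc9ccccc9)c(OCc9ccccc9)c(OCc9ccccc9)c1 | intermediate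

11 | 4β-(2-hydroxyethoxy)-5,7,3',4',5'-penta-O-benzyl-EGC (2R; 2,3-cis-3,4-trans) | O[C@@H]1[C@@H](OCCO)c2c(OCc9ccccc9)cc(OCc9ccccc9)cc2O[C@@H]1c1cc(OCc9ccccc9)c(OCc9ccccc9)c(OCc9ccccc9)c1 | intermediate

12 | nonadeca-O-benzyl trimer: top unit (2R,3R,4R) with free 3-OH, middle unit (2R,3R,4S) 3-O-[tri-O-benzylgalloyl], bottom unit (2R,3R) 3-O-benzyl; both links 4β→8 | O=C(O[C@@H]1[C@@H](c2c(OCc9ccccc9)cc(OCc9ccccc9)c3c2O[C@H](c2cc(OCc9ccccc9)c(OCc9ccccc9)c(OCc9ccccc9)c2)[C@H](OCc9ccccc9)C3)c2c(OCc9ccccc9)cc(OCc9ccccc9)c([C@H]3c4c(OCc9ccccc9)cc(OCc9ccccc9)cc4O[C@H](c4cc(OCc9ccccc9)c(OCc9ccccc9)c(OCc9ccccc9)c4)[C@@H]3O)c2O[C@@H]1c1cc(OCc9ccccc9)c(OCc9ccccc9)c(OCc9ccccc9)c1)c1cc(OCc9ccccc9)c(OCc9ccccc9)c(OCc9ccccc9)c1 | intermediate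

13 | CNP0278699.1, epigallocatechin-(4β→8)-epigallocatechin 3-O-gallate-(4β→8)-epigallocatechin | O=C(O[C@@H]1[C@@H](c2c(O)cc(O)c3c2O[C@H](c2cc(O)c(O)c(O)c2)[C@H](O)C3)c2c(O)cc(O)c([C@H]3c4c(O)cc(O)cc4O[C@H](c4cc(O)c(O)c(O)c4)[C@@H]3O)c2O[C@@H]1c1cc(O)c(O)c(O)c1)c1cc(O)c(O)c(O)c1 | target

**Count and risks**

Total steps: 10. Longest linear sequence: 8 steps (1 → 2 → 4 → 5 → 7 → 8 → 10 → 12 → 13, that is steps 1, 3, 4, 5, 6, 7, 9, 10).

The three steps most likely to fail:

Step 5, the enolonium arylation. The iodane 6 may be captured by tosylate instead of the arene. It may also lose H-2 to give an achiral 3-oxyflavylium, which would erase C2. The arene may react at C6, or product 7 may be arylated again. Fallback: put the reversed polarity on the arene instead of the ketone. Setting out from 3, NBS (CH2Cl2, −78 → 0 °C) gives 8-bromo-3,5,7,3',4',5'-hexa-O-benzyl-EGC F1. Palladium-catalysed α-arylation of silyl enol ether 5 with this aryl bromide (Pd(OAc)2, P(t-Bu)3, ZnF2, CsF, DMF, 70 °C) then comes back to the route at ketone 7.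

Step 7, the Mitsunobu inversion that installs the gallate. The alcohol is flanked by two aryl-bearing carbons. The ring oxygen O1 or ring A, both anti-periplanar to the leaving group, may participate and give ring contraction or retention.

Step 9, the coupling of donor 11 with the dimer 10 in near-equimolar amounts. The free C8 of 11 can attack its own cation and give oligomers, and C6 positions of 10 may compete. Fallback: block C8 of the donor. Setting out from 2, NBS (CH2Cl2, −78 °C) gives 8-bromo-penta-O-benzyl-EGC F2. DDQ/ethylene glycol gives its 4β-(2-hydroxyethoxy) derivative F3. TMSOTf coupling of F3 with 10 gives the 8-bromo nonadeca-O-benzyl trimer F4. Hydrogenolysis with added Et3N (H2, Pd(OH)2/C, THF/MeOH) removes the bromide together with the benzyl groups and comes back to the route at 13.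

**Further compounds**

F1 | step 5 | 8-bromo-3,5,7,3',4',5'-hexa-O-benzyl-EGC (2R,3R) | C(c9ccccc9)O[C@@H]1Cc2c(OCc9ccccc9)cc(OCc9ccccc9)c(Br)c2O[C@@H]1c1cc(OCc9ccccc9)c(OCc9ccccc9)c(OCc9ccccc9)c1

F2 | step 9 | 8-bromo-5,7,3',4',5'-penta-O-benzyl-EGC (2R,3R) | O[C@@H]1Cc2c(OCc9ccccc9)cc(OCc9ccccc9)c(Br)c2O[C@@H]1c1cc(OCc9ccccc9)c(OCc9ccccc9)c(OCc9ccccc9)c1

F3 | step 9 | 8-bromo-4β-(2-hydroxyethoxy)-5,7,3',4',5'-penta-O-benzyl-EGC (2,3-cis-3,4-trans) | O[C@@H]1[C@@H](OCCO)c2c(OCc9ccccc9)cc(OCc9ccccc9)c(Br)c2O[C@@H]1c1cc(OCc9ccccc9)c(OCc9ccccc9)c(OCc9ccccc9)c1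

F4 | step 9 | 8-bromo nonadeca-O-benzyl trimer (12 with bromine at C8 of the top unit) | O=C(O[C@@H]1[C@@H](c2c(OCc9ccccc9)cc(OCc9ccccc9)c3c2O[C@H](c2cc(OCc9ccccc9)c(OCc9ccccc9)c(OCc9ccccc9)c2)[C@H](OCc9ccccc9)C3)c2c(OCc9ccccc9)cc(OCc9ccccc9)c([C@H]3c4c(OCc9ccccc9)cc(OCc9ccccc9)c(Br)c4O[C@H](c4cc(OCc9ccccc9)c(OCc9ccccc9)c(OCc9ccccc9)c4)[C@@H]3O)c2O[C@@H]1c1cc(OCc9ccccc9)c(OCc9ccccc9)c(OCc9ccccc9)c1)c1cc(OCc9ccccc9)c(OCc9ccccc9)c(OCc9ccccc9)c1
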